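## The problem

The target is a trans-fused bicyclo[8.4.0]tetradecane: a cyclohexane (C1, C10–C14) joined at C1–C10 to a ten-membered carbocycle (C1–C10). The large ring holds a Z,Z-1,3-diene (C3=C4, C5=C6), and a γ-lactone (C7, C8, C17, C19, O) is fused to it at C7–C8. Eleven stereocentres have to be set (C1, C2, C7, C8, C9, C10, C11, C12, C13, C14, C17), two of them fully substituted carbons of the medium ring or its junction (C1, C8). Useful control lines exist. The axial C1 methyl (C15) can direct the oxygenation of C13/C14. A free C12 hydroxyl can direct the C11 spiro-epoxide. A free C14 hydroxyl is 1,3 to C2. The C7 oxygen can tether a nucleophile onto C8. The allylic chloride at C16, the spiro-epoxide, the β-hydroxy lactone (retro-aldol) and the four acetates next to a free cis C12 hydroxyl (acyl migration) rule out base, strong nucleophiles and reducing metals at the end. Direct closure of a ten-membered ring with two Z alkenes is the step most likely to fail for entropic and transannular reasons. The enabling feature is that C2 and C8 both carry oxygen and are 1,5-related through C1–C10–C9 and 1,7-related through C3–C7. A temporary C2–C8 bond therefore turns the ten-membered ring into a cyclopentane (C1, C2, C8, C9, C10) fused to a cycloheptadiene (C2–C8), in which both diene bonds can only be Z, and a glycol cleavage of that bond returns the macrocycle with ketones at C2 and C8.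

## Retrosynthesis

**Late functional groups (43 ← 42 ← 40 ← 39).** The C11–O epoxide bonds, the C16–Cl bond and the two silyl ethers are cut first. The epoxide and the allylic chloride would not survive SmI2, hydride or acid, so they come last. The free C12 hydroxyl of 42 is the only allylic alcohol in the molecule and should steer a vanadium peroxide to C11=C20 alone. The forward steps ask for selective chlorination of the primary allylic alcohol of 40 and for acidic, non-basic desilylation of 39.

**C2 carbinol and the acetates (39 ← 38 ← 37 ← 36).** The C2–H bond is cut back to the C2 ketone that the key step leaves behind. The acetonide on C13/C14 is removed before this reduction. The free C14 hydroxyl of 37 is 1,3 to the C2 carbonyl, and a boron chelate between them should give the 1,3-syn diol, which is the C2 configuration of the target. One acetylation then covers C2, C13 and C14 (38 → 39). A plain hydride reduction with no chelate would rest only on the conformation of the ten-membered ring.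

**Lactone (36 ← 35).** The C8–C17 bond is cut. The C8 ketone of 35 sits next to the C7 oxygen, so an α-bromopropionate on that oxygen can deliver C17 intramolecularly and create the C8 tertiary alcohol and the lactone in one step. A base-mediated aldol of a propionate would also enolise the acetates. An olefination would give a butenolide without the C8 hydroxyl. The forward reaction must reduce the C–Br bond faster than the α-acyloxy ketone.

**Key disconnection (35 ← 34).** The C2–C8 bond is restored in the reverse sense: diketone 35 comes from the cis-ditertiary diol 34 by glycol cleavage. 34 is a tricycle with five-, six- and seven-membered rings only, and its diene geometry is fixed by ring size. Both carbinol centres are erased, so only their cis relationship matters. They are placed on the β face (that of C15) because that is where a nucleophile entering C2 anti to the angular methyl leaves the hydroxyl, and where that hydroxyl can then deliver the C8 oxygen. The bromopropionate is put on C7 before the cleavage (33 → 34) so that no free α-ketol is handled afterwards.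

**C7 carbinol (34 ← 33 ← 32).** The C7–H bond is cut to the cycloheptadienone 32. Hydride should attack the convex face of the cis-fused bicyclo[5.3.0] unit, which is the face of the ring-fusion hydroxyls. That places the C7 oxygen trans to the C8 hydroxyl, as the target needs. The configuration of C7 therefore does not have to be controlled earlier.

**Seven-membered ring (32 ← 31 ← 30 ← 29 ← 28 ← 25 + 26).** The ring is closed at C3=C4 by metathesis of two monosubstituted vinyl groups. Closure at C5=C6 was rejected: it would need a 2-substituted diene on C2 whose internal Z alkene could close a cyclopentene with loss of the diene terminus. With closure at C3=C4 the only internal alkene is the trisubstituted, electron-poor C5=C6. The dienone 31 is cut at C4–C5 (Stille coupling of the Z-β-iodoenone 30), at C5–I (hydroiodination of ynone 29) and at C6–C7 (acetylide of commercial 26 onto aldehyde 25, then oxidation of 28).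

**Stereo relay in the five-membered ring (25 ← 24 ← 23 ← 22 ← 21 ← 20).** Three bonds are cut: C9–O, C8–O and C2–C3. In the forward sense vinyl adds to the enone 20 anti to C15 (21). The resulting β hydroxyl directs epoxidation of C8=C9 to the β face (22). Acetic acid then opens the epoxide at C9 with inversion (23). This gives the cis C2/C8 diol and the 9α-acetate from one controlling element. Double addition to a cyclopentane-1,2-dione was rejected: the second nucleophile would have to enter syn to the first or to the angular methyl, which leads to the trans diol, and such a dione enolises toward C9.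

**Cyclopentenone (20 ← 19 ← 18 ← 17 ← 16 ← 15).** C7 is attached at C8 by a Morita–Baylis–Hillman reaction with formaldehyde (18 → 19). The enone 18 comes from the 1,3-dione 16 through the less hindered enol triflate 17. The dione comes from the methyl ketone ester 15 by an intramolecular Claisen condensation that forms C8–C9. An aldol condensation of a keto aldehyde would be shorter but would put an epimerisable aldehyde α-hydrogen on C10, whereas the kinetic ketone enolate of 15 leaves C10 alone.

**Cyclohexane and first stereocentres (15 ← 14 ← 13 ← 12 ← 11 ← 8 ← 7 ← 6 ← 5 ← 1 + 2).** The cyclohexane oxygens and C20 are put on the monocycle, where the bulky silyloxyethyl group holds the C1 methyl axial. Dihydroxylation anti to it gives 7. Mannich methylenation at C11 gives 11. Reduction anti to the acetonide gives 12. The ring, C1 and C10 come from a catalytic enantioselective Diels–Alder reaction of 1 and 2 (C1–C14, C10–C11). The aldehyde of the cycloadduct takes a methyl Grignard reagent while the ketone is still masked. That methyl is C8, so the template bond C2–C8 is made in the first step from a commodity reagent.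

## Roads not taken

**Alternative 1: Diels–Alder as the strategic step.** The cut is C1–C14 and C10–C11. In the forward sense, enal ester and aminosilyloxydiene combine under a chiral trivalent chromium salen Lewis acid, and acid work-up gives the enone aldehyde A1.
- Merits: two commercial partners, one catalytic step, the quaternary C1 and C10 fixed in absolute terms, and an enone ready for the C12–C14 oxygens.
- Weak points: it settles two of eleven stereocentres and says nothing about the medium ring, the diene geometry or C2, C7, C8 and C9. The cationic chromium catalyst is best matched to carbamate-type aminodienes, and the basic dimethylamino diene is better served by a hydrogen-bond donor catalyst.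
- Comparison: this cycloaddition is not a rival. It is step 1 of the chosen route, where cycloadduct 3 is intercepted by MeMgBr before A1 would form. As a strategy on its own it is better in enantio-economy, but it leaves the macrocycle unsolved, and the chosen plan supplies that part.

**Alternative 2: Silyloxyfuran vinylogous aldol macrocyclisation at C6–C7.** The cut is C6–C7. In the forward sense, BF3·OEt2 activates the C6 enal of the seco compound A2, its 2-silyloxyfuran attacks through C7, and the ten-membered ring closes to the butenolide A3.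
- Merits: high convergence, ring and lactone carbons in one step, tolerance of acetates, and a C6 carbinol next to the C5 methylidene that could be turned into the C16 chloride by SN2′ displacement.
- Weak points: a ten-membered carbocycle is closed directly, against entropy and transannular strain and in competition with oligomerisation. The Z C3=C4 bond must be made and kept in an open chain. The C7 configuration comes from a medium-ring transition state. A3 carries a C8=C17 butenolide, so the C8 hydroxyl and the C17 hydrogen would need a stereoselective hydration of a tetrasubstituted, electron-poor alkene, for which no simple method exists.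
- Comparison: it is shorter on paper and avoids the redox detour at C2 and C8. The chosen plan sets against it a seven-membered ring closure, a diene geometry that cannot be wrong, and a Reformatsky step that gives the C8 hydroxyl and C17 directly.

**Alternative 3: Grob fragmentation.** The cut regenerates the C3–C8 bond shared by two six-membered rings in the hydroxy mesylate A4. In the forward sense, the potassium alkoxide of the C8 alcohol expels the C4 mesylate and gives the ten-membered C8 ketone A5 with the Z C3=C4 bond.
- Merits: the alkene geometry follows stereospecifically from C4. Only one ketone is formed, and C2 arrives with its oxygen and configuration in place. In both respects it is better than the chosen plan, which must create C2 after the ring expansion.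
- Weak points: three extra stereocentres (C3, C4, C8) must be built with an exact antiperiplanar relation only to be destroyed. The C4 mesylate is allylic to C5=C6 and prone to ionisation and SN2′ attack. The strong base excludes acetates, forces methoxymethyl ethers that are hard to remove at the end, and puts C7 (α to the new ketone) at risk of epimerisation.
- Comparison: the chosen plan answers the C2 problem with a reduction directed by the C14 hydroxyl, runs its ring expansion under buffered oxidative conditions that acetates tolerate, and makes its template diol from a Grignard addition and a directed epoxidation.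

Key step: step 27

## Remarks before the route

- Carbon numbers are those of the target skeleton (C15 = methyl on C1, C16 = chloromethyl carbon, C20 = epoxide methylene). On the cyclohexane and the rings fused to it, β is the face of C15 and α the face of H-10.
- "Core" in a name means the cyclohexane with 1β-methyl, 10α-H, 11-methylidene, 12α-triisopropylsilyloxy and 13α,14α-O-isopropylidene.
- Step 1 uses whichever enantiomer of the diol catalyst delivers the enantiomeric series drawn.
- Assumption: silyl ether 26 is bought. Compounds 4–14 are carried as both epimers at the side-chain carbinol (oxidised in step 9), 28 as both C7 epimers (oxidised in step 21), and 34, 35 as both epimers at the bromine-bearing carbon (lost in step 28).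

## Route

Step 1
Reactants: 1 ethyl (E)-3-methyl-4-oxobut-2-enoate; 2 (E)-1-(dimethylamino)-3-(tert-butyldimethylsilyloxy)buta-1,3-diene
Product: 5 ethyl (1S,2S)-2-(1-hydroxyethyl)-2-methyl-5-oxocyclohex-3-ene-1-carboxylate as both carbinol epimers, via silyl enol ether cycloadduct 3 (not isolated), via methyl carbinol cycloadduct 4 (not isolated)
Conditions: 1-naphthyl-TADDOL (20 mol%) of the handedness that gives (1S,2S)-5, toluene, −78 °C; then MeMgBr, THF, −78 °C; then aq. HF, MeCN, 0 °C
Reagents that add atoms: methylmagnesium bromide, C[Mg]Br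
Why: Hydrogen-bond-catalysed Diels–Alder reaction of an α-substituted enal with a 1-amino-3-silyloxydiene forms C1–C14 and C10–C11 with the diene CH2 terminus on the β-carbon of the enal; the chiral diol shields one face of the bound aldehyde and sets C1 and C10, and the E dienophile makes C2 and C9 trans. In cycloadduct 3 the ketone is still masked as the silyl enol ether, so MeMgBr adds only to the aldehyde (Grignard 1,2-addition, forming C2–C8), and HF then hydrolyses the enol ether and eliminates dimethylamine to the enone.

Step 2
Reactants: 5 ethyl (1S,2S)-2-(1-hydroxyethyl)-2-methyl-5-oxocyclohex-3-ene-1-carboxylate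
Product: 6 ethyl (1S,2S)-2-methyl-5-oxo-2-[1-(triethylsilyloxy)ethyl]cyclohex-3-ene-1-carboxylate
Conditions: Et3SiOTf, 2,6-lutidine, CH2Cl2, −78 °C
Reagents that add atoms: triethylsilyl trifluoromethanesulfonate, CC[Si](CC)(CC)OS(=O)(=O)C(F)(F)F
Why: Silyl triflate protection of a hindered secondary alcohol; the bulky silyloxyethyl group and the trans ester stay equatorial, which holds the C1 methyl axial for step 3.

Step 3
Reactants: 6 ethyl (1S,2S)-2-methyl-5-oxo-2-[1-(triethylsilyloxy)ethyl]cyclohex-3-ene-1-carboxylate
Product: 7 13α,14α-diol of 6 (ethyl 3,4-dihydroxy-2-methyl-5-oxo-2-[1-(triethylsilyloxy)ethyl]cyclohexane-1-carboxylate; both hydroxyls trans to the 2-methyl)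
Conditions: OsO4 (2 mol%), NMO, acetone–H2O, rt
Reagents that add atoms: 4-methylmorpholine N-oxide, C[N+]1([O-])CCOCC1; water, O
Why: Catalytic cis-dihydroxylation of the enone alkene with OsO4 and an N-oxide reoxidant; the reagent adds to C13=C14 anti to the axial C15 methyl on the neighbouring C1, so both new carbinols are α.

Step 4
Reactants: 7 13α,14α-diol
Product: 8 13α,14α-O-isopropylidene C12 ketone (acetonide of 7)
Conditions: Me2C(OMe)2, PPTS (cat.), CH2Cl2, rt
Reagents that add atoms: 2,2-dimethoxypropane, COC(C)(C)OC
Why: Acid-catalysed transketalisation of a cis-1,2-diol; it removes the β-hydroxy ketone, which could eliminate, and it will block the α face of C12 in step 6.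

Step 5
Reactants: 8 acetonide ketone
Product: 11 11-methylidene C12 ketone, via Mannich base 9 (not isolated), via trimethylammonium iodide 10 (not isolated)
Conditions: LiN(SiMe3)2, THF, −78 °C; CH2=NMe2+ I−; then MeI, CH2Cl2, rt; aq. NaHCO3
Reagents that add atoms: dimethyl(methylidene)ammonium iodide, C=[N+](C)C.[I-]
Why: α-Methylenation by Mannich reaction and elimination: kinetic enolisation occurs at the C11 methylene and not at the alkoxy-bearing C13, the enolate traps the iminium salt, and quaternisation followed by mild bicarbonate elimination gives the exocyclic enone without migration of the alkene toward C10.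

Step 6
Reactants: 11 11-methylidene C12 ketone
Product: 12 12α-alcohol (allylic alcohol cis to the C13 and C14 oxygens)
Conditions: NaBH4, CeCl3·7H2O, MeOH, −78 °C
Reagents that add atoms: none
Why: Luche 1,2-reduction of the exocyclic enone; hydride adds from the β face, anti to the acetonide and to the axial C14 oxygen, and gives the axial 12α-alcohol.

Step 7
Reactants: 12 12α-alcohol
Product: 13 12α-triisopropylsilyl ether
Conditions: iPr3SiOTf, 2,6-lutidine, CH2Cl2, 0 °C
Reagents that add atoms: triisopropylsilyl trifluoromethanesulfonate, CC(C)[Si](OS(=O)(=O)C(F)(F)F)(C(C)C)C(C)C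
Why: Silyl triflate protection of a hindered axial alcohol; the robust ether must outlast the acid of step 29 and keep C12 apart from the hydroxyls that are acetylated in step 31.

Step 8
Reactants: 13 12α-triisopropylsilyl ether
Product: 14 side-chain carbinol (triethylsilyl group removed)
Conditions: HF·pyridine, pyridine, THF, 0 °C
Reagents that add atoms: none
Why: Buffered fluoride cleaves a triethylsilyl ether much faster than a triisopropylsilyl ether or the acetonide (selective desilylation).

Step 9
Reactants: 14 side-chain carbinol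
Product: 15 methyl ketone ester (C2 acetyl on C1; C9 ethyl ester on C10; core)
Conditions: DMP, NaHCO3, CH2Cl2, rt
Reagents that add atoms: none
Why: Periodinane oxidation of a secondary alcohol to the ketone; both carbinol epimers converge on one compound.

Step 10
Reactants: 15 methyl ketone ester
Product: 16 trans-fused cyclopentane-2,9-dione on the core
Conditions: LiN(SiMe3)2 (2.2 equiv), THF, −78 → 0 °C; aq. NH4Cl
Reagents that add atoms: none
Why: Intramolecular Claisen condensation of a γ-keto ester: the C2 ketone can enolise only toward its methyl group (C8), and this kinetic enolate attacks the gauche, equatorial C9 ester to form C8–C9 and the five-membered ring. The acidic dione is formed as its enolate, which protects C10, so the trans ring fusion from step 1 is kept.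

Step 11
Reactants: 16 trans-fused cyclopentane-2,9-dione
Product: 17 C9 enol triflate of the dione (C8=C9; C2 ketone)
Conditions: Tf2O, Et3N, CH2Cl2, −78 °C
Reagents that add atoms: trifluoromethanesulfonic anhydride, O=S(=O)(OS(=O)(=O)C(F)(F)F)C(F)(F)F
Why: O-Sulfonylation of the 1,3-dione enolate occurs at the less hindered oxygen, the one on C9 remote from the quaternary C1, and leaves the C2 carbonyl (vinylogous triflate formation).

Step 12
Reactants: 17 C9 enol triflate
Product: 18 trans-fused cyclopentenone (C2 ketone; C8=C9)
Conditions: Pd(PPh3)4 (5 mol%), Bu3SnH, LiCl, THF, rt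
Reagents that add atoms: none
Why: Palladium-catalysed reduction of a vinyl triflate by tin hydride (oxidative addition to zerovalent palladium, hydride transfer, reductive elimination); the neutral conditions at room temperature avoid γ-deprotonation at C10.

Step 13
Reactants: 18 trans-fused cyclopentenone
Product: 19 8-(hydroxymethyl)cyclopentenone (C7 carbinol on C8)
Conditions: aq. HCHO, imidazole, THF–H2O, rt
Reagents that add atoms: formaldehyde, C=O
Why: Morita–Baylis–Hillman reaction of a cyclopentenone with formaldehyde: imidazole adds to C9, the enolate takes formaldehyde at C8, and elimination restores the enone with the C7–C8 bond in place.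

Step 14
Reactants: 19 8-(hydroxymethyl)cyclopentenone
Product: 20 8-(tert-butyldimethylsilyloxymethyl)cyclopentenone
Conditions: tBuMe2SiCl, imidazole, DMF, rt
Reagents that add atoms: tert-butyldimethylsilyl chloride, CC(C)(C)[Si](C)(C)Cl
Why: Standard silylation of a primary alcohol; with C7 capped, the C2 hydroxyl made in step 15 is the only director in step 16.

Step 15
Reactants: 20 8-(tert-butyldimethylsilyloxymethyl)cyclopentenone
Product: 21 2β-hydroxy-2α-vinyl allylic alcohol
Conditions: CH2=CHMgBr, CeCl3, THF, −78 °C
Reagents that add atoms: vinylmagnesium bromide, C=C[Mg]Br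
Why: 1,2-Addition of a vinylcerium reagent to a hindered, non-enolisable enone forms C2–C3; the nucleophile enters from the α face, anti to the axial C15 methyl on the adjacent C1, as in additions to trans-hydrindanones, so the hydroxyl is β.

Step 16
Reactants: 21 2β-hydroxy-2α-vinyl allylic alcohol
Product: 22 8β,9β-epoxide
Conditions: VO(acac)2 (5 mol%), tBuOOH, CH2Cl2, 0 °C → rt
Reagents that add atoms: tert-butyl hydroperoxide, CC(C)(C)OO
Why: Hydroxyl-directed epoxidation: the C2 alkoxide binds the vanadium peroxide and delivers oxygen to the trisubstituted C8=C9 bond on its own β face, which fixes the future C8 hydroxyl cis to the C2 hydroxyl. The monosubstituted vinyl group and the undirected C11 methylidene react far more slowly.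

Step 17
Reactants: 22 8β,9β-epoxide
Product: 23 9α-acetate 2β,8β-diol (C7 silyl ether)
Conditions: Ti(OiPr)4, AcOH, CH2Cl2, rt
Reagents that add atoms: acetic acid, CC(=O)O
Why: Titanium-mediated opening of a 2,3-epoxy alcohol by a carboxylic acid: the titanium bound to the C2 alkoxide and the epoxide directs the acid to the distal carbon C9, which is attacked with inversion from the open α face. This sets the 9α-acetate and leaves the C8–O bond as the β tertiary alcohol.

Step 18
Reactants: 23 9α-acetate 2β,8β-diol
Product: 24 C7 primary alcohol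
Conditions: HF·pyridine, pyridine, THF, 0 °C → rt
Reagents that add atoms: none
Why: Selective cleavage of a primary tert-butyldimethylsilyl ether in the presence of the secondary triisopropylsilyl ether and the acetonide under buffered fluoride.

Step 19
Reactants: 24 C7 primary alcohol
Product: 25 C7 aldehyde (α-hydroxy aldehyde on C8)
Conditions: DMP, NaHCO3, CH2Cl2, 0 °C
Reagents that add atoms: none
Why: Periodinane oxidation of a primary alcohol; the tertiary alcohols are inert, and C8 has no hydrogen, so the C9 acetate cannot be lost by β-elimination.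

Step 20
Reactants: 25 C7 aldehyde; 26 tert-butyl(diphenyl)(prop-2-yn-1-yloxy)silane
Product: 28 C7 propargylic alcohol as both C7 epimers, via lithium acetylide 27 (not isolated)
Conditions: 26, n-BuLi, THF, −78 °C; then 25, −78 °C; AcOH quench at −78 °C
Reagents that add atoms: none
Why: Addition of a lithium acetylide to an aldehyde forms C6–C7 and brings in C5 and C16; excess acetylide covers the two tertiary hydroxyls, and acetate esters are not attacked by acetylides at −78 °C. The C7 configuration is irrelevant because step 21 removes it.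

Step 21
Reactants: 28 C7 propargylic alcohol
Product: 29 C7 ynone
Conditions: DMP, NaHCO3, CH2Cl2, 0 °C
Reagents that add atoms: none
Why: Periodinane oxidation of a secondary propargylic alcohol to the alkynone under buffered, non-basic conditions.

Step 22
Reactants: 29 C7 ynone
Product: 30 (Z)-β-iodoenone (iodine on C5 cis to the C7 carbonyl)
Conditions: LiI, AcOH, MeCN, rt
Reagents that add atoms: lithium iodide, [Li+].[I-]
Why: Hydroiodination of an alkynone: iodide adds to C5 in conjugate fashion and the allenolate is protonated anti to iodine, which gives the Z-β-iodoenone with iodine cis to the carbonyl.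

Step 23
Reactants: 30 (Z)-β-iodoenone
Product: 31 dienone (vinyl on C5 cis to the C7 carbonyl)
Conditions: CH2=CHSnBu3, Pd2(dba)3 (cat.), AsPh3, NMP, rt
Reagents that add atoms: tributyl(vinyl)stannane, C=C[Sn](CCCC)(CCCC)CCCC
Why: Stille coupling of an alkenyl iodide proceeds with retention, forms C4–C5 and places C4 cis to C7, the geometry that ring closure needs.

Step 24
Reactants: 31 dienone
Product: 32 tricyclic cycloheptadienone (C7 ketone; 2β,8β-diol; 9α-acetate)
Conditions: second-generation Grubbs catalyst RuCl2(H2IMes)(PCy3)(=CHPh) (10 mol%), toluene (2 mM), 60 °C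
Reagents that add atoms: none
Why: Ring-closing metathesis of the two monosubstituted vinyl groups forms C3=C4 and the seven-membered ring. The trisubstituted, electron-poor C5=C6 bond and the 1,1-disubstituted C11 methylidene do not compete, and ring size forces both diene bonds to be Z.

Step 25
Reactants: 32 tricyclic cycloheptadienone
Product: 33 tricyclic 2β,7,8β-triol (C7 hydroxyl trans to the C8 hydroxyl)
Conditions: NaBH4, CeCl3·7H2O, MeOH, −78 °C
Reagents that add atoms: none
Why: Luche 1,2-reduction of the dienone; hydride attacks the convex face of the cis-fused bicyclo[5.3.0] unit, the face that carries the two ring-fusion hydroxyls. The C7 oxygen therefore ends up on the concave side, trans to the C8 hydroxyl, which is the C7 configuration of the target.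

Step 26
Reactants: 33 tricyclic 2β,7,8β-triol
Product: 34 tricyclic cis-2β,8β-diol 7-(2-bromopropanoate)
Conditions: MeCHBrCOBr, pyridine, CH2Cl2, −40 → 0 °C
Reagents that add atoms: 2-bromopropanoyl bromide, CC(Br)C(=O)Br
Why: Acylation of the secondary allylic alcohol with an acyl bromide; the two tertiary hydroxyls do not react under these conditions, so the diol stays free for step 27.

Step 27
Reactants: 34 tricyclic cis-2β,8β-diol 7-(2-bromopropanoate)
Product: 35 bicyclic ten-membered 2,8-diketone with the Z,Z-diene and the 7-(2-bromopropanoate)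
Conditions: Pb(OAc)4, pyridine, CH2Cl2, −20 → 0 °C
Reagents that add atoms: none
Why: The two cis tertiary hydroxyls displace acetate from tetravalent lead and form a five-membered cyclic lead diester, which collapses in a concerted two-electron fragmentation to the C2 and C8 ketones and Pb(OAc)2 of divalent lead (Criegee glycol cleavage). The closest known reaction type is the lead tetraacetate cleavage of ring-fusion cis-1,2-diols of fused bicycles to medium-ring diketones. No bond is formed, so no mode of ring closure has to be judged: breaking the shared C2–C8 bond merges the cyclopentane and the cycloheptadiene into the ten-membered ring, a ring expansion by fragmentation. No stereocentre is created; C2 and C8 become trigonal and C1, C7, C9 and C10 are not touched. The step needs selectivity for the diol over every other oxygen and over the diene, and the alkene geometry must survive: all other hydroxyls are acylated, silylated or ketalised, a 1,3-diene reacts with lead tetraacetate far more slowly than a cis-diol at −20 °C, and both double bonds are Z because they were made inside a seven-membered ring. The cis relationship that the cyclic diester requires was fixed by the directed epoxidation of step 16. Pyridine buffers the acetic acid set free, so the C8 ketone between the C7 and C9 oxygens is not enolised.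

Step 28
Reactants: 35 bicyclic ten-membered 2,8-diketone
Product: 36 γ-lactone with 8-hydroxyl and C2 ketone (C7, C8 and C17 as in the target; acetonide retained)
Conditions: SmI2 (2.2 equiv, slow addition), THF, −78 °C
Reagents that add atoms: none
Why: Intramolecular Reformatsky reaction: divalent samarium reduces the C–Br bond to a trivalent samarium enolate, which adds to the adjacent C8 ketone through a chelated five-membered transition state and forms C8–C17, the tertiary alcohol and the lactone. The short tether from the C7 oxygen allows attack on one face of C8 only, and C17 is expected to place its methyl anti to C9, the more stable arrangement that is also reachable by equilibration.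

Step 29
Reactants: 36 γ-lactone with 8-hydroxyl and C2 ketone
Product: 37 13α,14α-diol C2 ketone
Conditions: AcOH–H2O (4:1), 40 °C
Reagents that add atoms: none
Why: Acid hydrolysis of the isopropylidene ketal while C2 is still a ketone, so that no acid-labile dienyl carbinol is present; the triisopropylsilyl and tert-butyldiphenylsilyl ethers tolerate these conditions, and the C14 hydroxyl is freed for step 30.

Step 30
Reactants: 37 13α,14α-diol C2 ketone
Product: 38 2,13α,14α-triol (C2 as in the target)
Conditions: Et2BOMe, THF–MeOH, −78 °C; NaBH4; then AcOH, MeOH evaporation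
Reagents that add atoms: none
Why: Narasaka–Prasad reduction of a β-hydroxy ketone: the diethylboron chelate between the C14 oxygen and the C2 carbonyl is a half-chair fused to the cyclohexane, with C13 equatorial and C10 axial. External hydride adds axially, anti to C10, and gives the 1,3-syn diol, which is the C2 configuration of the target; the chelated conjugated ketone is reduced in the 1,2 sense.

Step 31
Reactants: 38 2,13α,14α-triol
Product: 39 2,9,13,14-tetraacetate 12-triisopropylsilyl 16-tert-butyldiphenylsilyl ether
Conditions: Ac2O, DMAP, pyridine, CH2Cl2, rt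
Reagents that add atoms: acetic anhydride, CC(=O)OC(C)=O
Why: Nucleophile-catalysed acetylation of the three secondary alcohols at C2, C13 and C14; the tertiary C8 hydroxyl next to the lactone is not acylated under these conditions.

Step 32
Reactants: 39 tetraacetate bis-silyl ether
Product: 40 12α,16-diol tetraacetate
Conditions: aq. HF (48%), MeCN, 0 °C → rt
Reagents that add atoms: none
Why: Acidic fluoride cleaves both silyl ethers without base, which avoids acetyl migration from C13 to the cis C12 hydroxyl and leaves the lactone and the allylic acetate alone.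

Step 33
Reactants: 40 12α,16-diol tetraacetate
Product: 42 C16 allylic chloride with free 12α-hydroxyl, via allylic mesylate 41 (not isolated)
Conditions: MsCl (1.05 equiv), LiCl, 2,4,6-collidine, DMF, 0 °C
Reagents that add atoms: lithium chloride, [Li+].[Cl-]
Why: The unhindered primary allylic alcohol is mesylated much faster than the axial, hindered C12 hydroxyl, and chloride displaces the primary mesylate in situ by SN2.

Step 34
Reactants: 42 C16 allylic chloride
Product: 43 CNP0282558.2 (target)
Conditions: VO(acac)2 (5 mol%), tBuOOH, CH2Cl2, 0 °C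
Reagents that add atoms: tert-butyl hydroperoxide, CC(C)(C)OO
Why: Hydroxyl-directed epoxidation: the 12α-alkoxide delivers the oxygen to the α face of the adjacent C11 methylidene and gives the spiro-epoxide with oxygen cis to the C12 hydroxyl. The diene has no free allylic hydroxyl, the C8 hydroxyl is only homoallylic and tertiary, and the chloromethyl group deactivates C5=C6.

## Compound list

1 | ethyl (E)-3-methyl-4-oxobut-2-enoate | CCOC(=O)/C=C(\C)C=O | starting material
2 | (E)-1-(dimethylamino)-3-(tert-butyldimethylsilyloxy)buta-1,3-diene | CN(C)/C=C/C(=C)O[Si](C)(C)C(C)(C)C | starting material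
3 | ethyl 5-(tert-butyldimethylsilyloxy)-3-(dimethylamino)-2-formyl-2-methylcyclohex-4-ene-1-carboxylate (ester and formyl trans; amino-bearing carbon not defined) | CCOC(=O)[C@H]1CC(O[Si](C)(C)C(C)(C)C)=CC(N(C)C)[C@]1(C)C=O | intermediate
4 | ethyl 5-(tert-butyldimethylsilyloxy)-3-(dimethylamino)-2-(1-hydroxyethyl)-2-methylcyclohex-4-ene-1-carboxylate | CCOC(=O)[C@H]1CC(O[Si](C)(C)C(C)(C)C)=CC(N(C)C)[C@]1(C)C(C)O | intermediate
5 | ethyl (1S,2S)-2-(1-hydroxyethyl)-2-methyl-5-oxocyclohex-3-ene-1-carboxylate (both carbinol epimers) | O=C1C[C@H](C(=O)OCC)[C@@](C)(C(C)O)C=C1 | intermediate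
6 | ethyl (1S,2S)-2-methyl-5-oxo-2-[1-(triethylsilyloxy)ethyl]cyclohex-3-ene-1-carboxylate | O=C1C[C@H](C(=O)OCC)[C@@](C)(C(C)O[Si](CC)(CC)CC)C=C1 | intermediate
7 | ethyl 3,4-dihydroxy-2-methyl-5-oxo-2-[1-(triethylsilyloxy)ethyl]cyclohexane-1-carboxylate, 13α,14α-diol (hydroxyls cis, trans to the 2-methyl) | O[C@H]1C(=O)C[C@H](C(=O)OCC)[C@@](C)(C(C)O[Si](CC)(CC)CC)[C@H]1O | intermediate
8 | 13α,14α-O-isopropylidene derivative of 7 (C12 ketone) | CC1(C)O[C@H]2C(=O)C[C@H](C(=O)OCC)[C@@](C)(C(C)O[Si](CC)(CC)CC)[C@H]2O1 | intermediate
9 | C11 (dimethylamino)methyl ketone, Mannich base of 8 (C11 not defined) | CC1(C)O[C@H]2C(=O)C(CN(C)C)[C@H](C(=O)OCC)[C@@](C)(C(C)O[Si](CC)(CC)CC)[C@H]2O1 | intermediate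
10 | trimethylammonium iodide of 9 | CC1(C)O[C@H]2C(=O)C(C[N+](C)(C)C)[C@H](C(=O)OCC)[C@@](C)(C(C)O[Si](CC)(CC)CC)[C@H]2O1.[I-] | intermediate
11 | 11-methylidene C12 ketone (acetonide, ethyl ester, triethylsilyloxyethyl side chain) | CC1(C)O[C@H]2C(=O)C(=C)[C@H](C(=O)OCC)[C@@](C)(C(C)O[Si](CC)(CC)CC)[C@H]2O1 | intermediate
12 | 12α-alcohol of 11 (hydroxyl cis to the acetonide oxygens) | CC1(C)O[C@H]2[C@@H](O)C(=C)[C@H](C(=O)OCC)[C@@](C)(C(C)O[Si](CC)(CC)CC)[C@H]2O1 | intermediate
13 | 12α-triisopropylsilyl ether of 12 | CC1(C)O[C@H]2[C@@H](O[Si](C(C)C)(C(C)C)C(C)C)C(=C)[C@H](C(=O)OCC)[C@@](C)(C(C)O[Si](CC)(CC)CC)[C@H]2O1 | intermediate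
14 | side-chain carbinol: core with 1-(1-hydroxyethyl) on C1 and ethyl ester on C10 | CC1(C)O[C@H]2[C@@H](O[Si](C(C)C)(C(C)C)C(C)C)C(=C)[C@H](C(=O)OCC)[C@@](C)(C(C)O)[C@H]2O1 | intermediate
15 | methyl ketone ester: core with acetyl (C2, C8) on C1 and ethyl ester (C9) on C10, trans | CC1(C)O[C@H]2[C@@H](O[Si](C(C)C)(C(C)C)C(C)C)C(=C)[C@H](C(=O)OCC)[C@@](C)(C(C)=O)[C@H]2O1 | intermediate
16 | trans-fused cyclopentane-2,9-dione on the core (C8 methylene) | CC1(C)O[C@H]2[C@@H](O[Si](C(C)C)(C(C)C)C(C)C)C(=C)[C@@H]3C(=O)CC(=O)[C@@]3(C)[C@H]2O1 | intermediate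
17 | C9 enol triflate of 16 (C8=C9; C2 ketone) | CC1(C)O[C@H]2[C@@H](O[Si](C(C)C)(C(C)C)C(C)C)C(=C)[C@@H]3C(OS(=O)(=O)C(F)(F)F)=CC(=O)[C@@]3(C)[C@H]2O1 | intermediate
18 | trans-fused cyclopentenone on the core (C2 ketone; C8=C9) | CC1(C)O[C@H]2[C@@H](O[Si](C(C)C)(C(C)C)C(C)C)C(=C)[C@@H]3C=CC(=O)[C@@]3(C)[C@H]2O1 | intermediate
19 | 8-(hydroxymethyl)cyclopentenone (C7 carbinol) | CC1(C)O[C@H]2[C@@H](O[Si](C(C)C)(C(C)C)C(C)C)C(=C)[C@@H]3C=C(CO)C(=O)[C@@]3(C)[C@H]2O1 | intermediate
20 | 8-(tert-butyldimethylsilyloxymethyl)cyclopentenone | CC1(C)O[C@H]2[C@@H](O[Si](C(C)C)(C(C)C)C(C)C)C(=C)[C@@H]3C=C(CO[Si](C)(C)C(C)(C)C)C(=O)[C@@]3(C)[C@H]2O1 | intermediate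
21 | 2β-hydroxy-2α-vinyl cyclopentene (C8=C9; C7 silyl ether) | CC1(C)O[C@H]2[C@@H](O[Si](C(C)C)(C(C)C)C(C)C)C(=C)[C@@H]3C=C(CO[Si](C)(C)C(C)(C)C)[C@@](O)(C=C)[C@@]3(C)[C@H]2O1 | intermediate
22 | 8β,9β-epoxide of 21 | CC1(C)O[C@H]2[C@@H](O[Si](C(C)C)(C(C)C)C(C)C)C(=C)[C@@H]3[C@@H]4O[C@]4(CO[Si](C)(C)C(C)(C)C)[C@@](O)(C=C)[C@@]3(C)[C@H]2O1 | intermediate
23 | 9α-acetoxy-2β,8β-diol (2α-vinyl; 8α-silyloxymethyl) | CC1(C)O[C@H]2[C@@H](O[Si](C(C)C)(C(C)C)C(C)C)C(=C)[C@@H]3[C@@H](OC(C)=O)[C@@](O)(CO[Si](C)(C)C(C)(C)C)[C@@](O)(C=C)[C@@]3(C)[C@H]2O1 | intermediate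
24 | C7 primary alcohol (9α-acetoxy-2β,8β-diol; 8α-hydroxymethyl) | CC1(C)O[C@H]2[C@@H](O[Si](C(C)C)(C(C)C)C(C)C)C(=C)[C@@H]3[C@@H](OC(C)=O)[C@@](O)(CO)[C@@](O)(C=C)[C@@]3(C)[C@H]2O1 | intermediate
25 | C7 aldehyde (8α-formyl) | CC1(C)O[C@H]2[C@@H](O[Si](C(C)C)(C(C)C)C(C)C)C(=C)[C@@H]3[C@@H](OC(C)=O)[C@@](O)(C=O)[C@@](O)(C=C)[C@@]3(C)[C@H]2O1 | intermediate
26 | tert-butyl(diphenyl)(prop-2-yn-1-yloxy)silane | C#CCO[Si](c1ccccc1)(c1ccccc1)C(C)(C)C | starting material
27 | lithium acetylide of 26 | [Li]C#CCO[Si](c1ccccc1)(c1ccccc1)C(C)(C)C | intermediate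
28 | C7 propargylic alcohol (both C7 epimers; C16 tert-butyldiphenylsilyl ether) | CC1(C)O[C@H]2[C@@H](O[Si](C(C)C)(C(C)C)C(C)C)C(=C)[C@@H]3[C@@H](OC(C)=O)[C@@](O)(C(O)C#CCO[Si](c4ccccc4)(c4ccccc4)C(C)(C)C)[C@@](O)(C=C)[C@@]3(C)[C@H]2O1 | intermediate
29 | C7 ynone | CC1(C)O[C@H]2[C@@H](O[Si](C(C)C)(C(C)C)C(C)C)C(=C)[C@@H]3[C@@H](OC(C)=O)[C@@](O)(C(=O)C#CCO[Si](c4ccccc4)(c4ccccc4)C(C)(C)C)[C@@](O)(C=C)[C@@]3(C)[C@H]2O1 | intermediate
30 | (Z)-β-iodoenone (C5 iodine cis to the C7 carbonyl) | CC1(C)O[C@H]2[C@@H](O[Si](C(C)C)(C(C)C)C(C)C)C(=C)[C@@H]3[C@@H](OC(C)=O)[C@@](O)(C(=O)/C=C(\I)CO[Si](c4ccccc4)(c4ccccc4)C(C)(C)C)[C@@](O)(C=C)[C@@]3(C)[C@H]2O1 | intermediate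
31 | dienone (C5 vinyl cis to the C7 carbonyl) | CC1(C)O[C@H]2[C@@H](O[Si](C(C)C)(C(C)C)C(C)C)C(=C)[C@@H]3[C@@H](OC(C)=O)[C@@](O)(C(=O)/C=C(\C=C)CO[Si](c4ccccc4)(c4ccccc4)C(C)(C)C)[C@@](O)(C=C)[C@@]3(C)[C@H]2O1 | intermediate
32 | tricyclic cycloheptadienone (C7 ketone; cis-2β,8β-diol; 9α-acetate) | CC1(C)O[C@H]2[C@@H](O[Si](C(C)C)(C(C)C)C(C)C)C(=C)[C@@H]3[C@@H](OC(C)=O)[C@@]4(O)C(=O)C=C(CO[Si](c5ccccc5)(c5ccccc5)C(C)(C)C)C=C[C@@]4(O)[C@@]3(C)[C@H]2O1 | intermediate
33 | tricyclic 2β,7,8β-triol (C7 hydroxyl trans to the C8 hydroxyl) | CC1(C)O[C@H]2[C@@H](O[Si](C(C)C)(C(C)C)C(C)C)C(=C)[C@@H]3[C@@H](OC(C)=O)[C@@]4(O)[C@@H](O)C=C(CO[Si](c5ccccc5)(c5ccccc5)C(C)(C)C)C=C[C@@]4(O)[C@@]3(C)[C@H]2O1 | intermediate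
34 | tricyclic cis-2β,8β-diol 7-(2-bromopropanoate) (key-step precursor) | CC1(C)O[C@H]2[C@@H](O[Si](C(C)C)(C(C)C)C(C)C)C(=C)[C@@H]3[C@@H](OC(C)=O)[C@@]4(O)[C@@H](OC(=O)C(C)Br)C=C(CO[Si](c5ccccc5)(c5ccccc5)C(C)(C)C)C=C[C@@]4(O)[C@@]3(C)[C@H]2O1 | intermediate
35 | bicyclic ten-membered 2,8-diketone, Z,Z-diene, 7-(2-bromopropanoate) (key-step product) | CC1(C)O[C@H]2[C@@H](O[Si](C(C)C)(C(C)C)C(C)C)C(=C)[C@@H]3[C@@H](OC(C)=O)C(=O)[C@H](/C=C(CO[Si](c4ccccc4)(c4ccccc4)C(C)(C)C)\C=C/C(=O)[C@@]3(C)[C@H]2O1)OC(=O)C(C)Br | intermediate
36 | γ-lactone with 8-hydroxyl and C2 ketone (acetonide, two silyl ethers) | CC1(C)O[C@H]2[C@@H](O[Si](C(C)C)(C(C)C)C(C)C)C(=C)[C@@H]3[C@@H](OC(C)=O)[C@@]4(O)[C@H](/C=C(CO[Si](c5ccccc5)(c5ccccc5)C(C)(C)C)\C=C/C(=O)[C@@]3(C)[C@H]2O1)OC(=O)[C@@H]4C | intermediate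
37 | 13α,14α-diol C2 ketone | O[C@H]1[C@@H](O[Si](C(C)C)(C(C)C)C(C)C)C(=C)[C@@H]2[C@@H](OC(C)=O)[C@@]3(O)[C@H](/C=C(CO[Si](c4ccccc4)(c4ccccc4)C(C)(C)C)\C=C/C(=O)[C@@]2(C)[C@H]1O)OC(=O)[C@@H]3C | intermediate
38 | 2,13α,14α-triol | O[C@H]1[C@@H](O[Si](C(C)C)(C(C)C)C(C)C)C(=C)[C@@H]2[C@@H](OC(C)=O)[C@@]3(O)[C@H](/C=C(CO[Si](c4ccccc4)(c4ccccc4)C(C)(C)C)\C=C/[C@@H](O)[C@@]2(C)[C@H]1O)OC(=O)[C@@H]3C | intermediate
39 | 2,9,13,14-tetraacetate 12-triisopropylsilyl 16-tert-butyldiphenylsilyl ether | CC(=O)O[C@H]1[C@@H](O[Si](C(C)C)(C(C)C)C(C)C)C(=C)[C@@H]2[C@@H](OC(C)=O)[C@@]3(O)[C@H](/C=C(CO[Si](c4ccccc4)(c4ccccc4)C(C)(C)C)\C=C/[C@@H](OC(C)=O)[C@@]2(C)[C@H]1OC(C)=O)OC(=O)[C@@H]3C | intermediate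
40 | 12α,16-diol tetraacetate | CC(=O)O[C@H]1[C@@H](O)C(=C)[C@@H]2[C@@H](OC(C)=O)[C@@]3(O)[C@H](/C=C(CO)\C=C/[C@@H](OC(C)=O)[C@@]2(C)[C@H]1OC(C)=O)OC(=O)[C@@H]3C | intermediate
41 | C16 methanesulfonate of 40 | CC(=O)O[C@H]1[C@@H](O)C(=C)[C@@H]2[C@@H](OC(C)=O)[C@@]3(O)[C@H](/C=C(COS(C)(=O)=O)\C=C/[C@@H](OC(C)=O)[C@@]2(C)[C@H]1OC(C)=O)OC(=O)[C@@H]3C | intermediate
42 | C16 chloride with 11-methylidene and free 12α-hydroxyl | CC(=O)O[C@H]1[C@@H](O)C(=C)[C@@H]2[C@@H](OC(C)=O)[C@@]3(O)[C@H](/C=C(CCl)\C=C/[C@@H](OC(C)=O)[C@@]2(C)[C@H]1OC(C)=O)OC(=O)[C@@H]3C | intermediate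
43 | CNP0282558.2 | CC(=O)O[C@H]1[C@@H](O)[C@]2(CO2)[C@@H]2[C@@H](OC(C)=O)[C@@]3(O)[C@H](/C=C(CCl)\C=C/[C@@H](OC(C)=O)[C@@]2(C)[C@H]1OC(C)=O)OC(=O)[C@@H]3C | target

## Step count and least certain steps

Total: 34 steps. Longest linear sequence: 34 steps (1 and 2 to 43; 26 is bought and enters at step 20).

**Step 27 (key step).** The two carbinols are fully substituted and crowded, so formation of the cyclic lead diester may be slow. Acetoxylation of the diene can then compete, or the new C8 ketone may enolise toward C7 and lose the C7 configuration. Fallback from 34 to 35: alkoxyl-radical β-scission with PhI(OAc)2 and I2 under visible light. The C8 alkoxyl radical breaks C2–C8 in a one-electron step that needs no cyclic diester, and the stabilised C2 radical (α-hydroxy, dienylic) is oxidised on to the ketone. No new compound is made.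

**Step 28.** Electron transfer to the C8 ketone may expel the C9 acetoxy or the C7 acyloxy group, since α-acyloxy ketones are cleaved by SmI2. The dienone may be reduced, or the enolate may add to the wrong face of C8 or give the wrong C17 epimer. Fallback from 35: halide exchange with NaI in acetone gives the α-iodopropanoate F1. Triethylborane with a trace of air then abstracts iodine and forms a boron enolate (radical Reformatsky-type aldol), which closes to 36 without any reducing metal.

**Step 22.** The tertiary C8 hydroxyl may add to the ynone or displace iodide from the iodoenone by addition and elimination, diverting material to a 3(2H)-furanone, and the Z geometry may leak. Fallback from 28: the cis-diol is tied up with PhB(OH)2 and MgSO4 as the cyclic phenylboronate F2. This is oxidised with DMP to the ynone boronate F3, hydroiodinated to the iodoenone boronate F4 and coupled with tributyl(vinyl)stannane to the dienone boronate F5. Exchange with pinacol then releases the diol and returns to 31.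

**Step 17.** The nucleophile has to attack C9 next to the quaternary C8, so opening may be slow. The Lewis acid may instead trigger a semipinacol shift of the vinyl group from C2 to C8, or attack at C8. Fallback from 21: hydrogen-bond-directed dihydroxylation with OsO4·TMEDA on the face of the C2 hydroxyl gives the 2β,8β,9β-triol F6. DMP oxidises its only secondary alcohol to the C9 ketone F7. Me4NBH(OAc)3 delivers hydride from the C8 hydroxyl and gives the 9α-alcohol F8. Ac2O in pyridine acetylates the secondary hydroxyl and returns to 23.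

**Step 30.** The ten-membered dienone may not adopt the boron chelate, for example if the C8 hydroxyl closes a transannular hemiketal on C2, so facial selectivity or 1,2-selectivity may be poor. Fallback from 36: Corey–Bakshi–Shibata reduction with the oxazaborolidine enantiomer matched to the required face and catecholborane (reagent control in place of chelation) gives the C2 alcohol F9 with the acetonide still on. Hydrolysis with aqueous acetic acid then returns to 38.

## Further compounds

F0 | step 27 | none | none
F1 | step 28 | ten-membered 2,8-diketone 7-(2-iodopropanoate) | CC1(C)O[C@H]2[C@@H](O[Si](C(C)C)(C(C)C)C(C)C)C(=C)[C@@H]3[C@@H](OC(C)=O)C(=O)[C@H](/C=C(CO[Si](c4ccccc4)(c4ccccc4)C(C)(C)C)\C=C/C(=O)[C@@]3(C)[C@H]2O1)OC(=O)C(C)I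
F2 | step 22 | cyclic phenylboronate of the 2β,8β-diol of 28 | CC1(C)O[C@H]2[C@@H](O[Si](C(C)C)(C(C)C)C(C)C)C(=C)[C@@H]3[C@@H](OC(C)=O)[C@@](O4)(C(O)C#CCO[Si](c5ccccc5)(c5ccccc5)C(C)(C)C)[C@@](OB4c5ccccc5)(C=C)[C@@]3(C)[C@H]2O1
F3 | step 22 | C7 ynone phenylboronate | CC1(C)O[C@H]2[C@@H](O[Si](C(C)C)(C(C)C)C(C)C)C(=C)[C@@H]3[C@@H](OC(C)=O)[C@@](O4)(C(=O)C#CCO[Si](c5ccccc5)(c5ccccc5)C(C)(C)C)[C@@](OB4c5ccccc5)(C=C)[C@@]3(C)[C@H]2O1
F4 | step 22 | (Z)-β-iodoenone phenylboronate | CC1(C)O[C@H]2[C@@H](O[Si](C(C)C)(C(C)C)C(C)C)C(=C)[C@@H]3[C@@H](OC(C)=O)[C@@](O4)(C(=O)/C=C(\I)CO[Si](c5ccccc5)(c5ccccc5)C(C)(C)C)[C@@](OB4c5ccccc5)(C=C)[C@@]3(C)[C@H]2O1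
F5 | step 22 | dienone phenylboronate | CC1(C)O[C@H]2[C@@H](O[Si](C(C)C)(C(C)C)C(C)C)C(=C)[C@@H]3[C@@H](OC(C)=O)[C@@](O4)(C(=O)/C=C(\C=C)CO[Si](c5ccccc5)(c5ccccc5)C(C)(C)C)[C@@](OB4c5ccccc5)(C=C)[C@@]3(C)[C@H]2O1
F6 | step 17 | 2β,8β,9β-triol (2α-vinyl; 8α-silyloxymethyl) | CC1(C)O[C@H]2[C@@H](O[Si](C(C)C)(C(C)C)C(C)C)C(=C)[C@@H]3[C@H](O)[C@@](O)(CO[Si](C)(C)C(C)(C)C)[C@@](O)(C=C)[C@@]3(C)[C@H]2O1
F7 | step 17 | 2β,8β-dihydroxy C9 ketone | CC1(C)O[C@H]2[C@@H](O[Si](C(C)C)(C(C)C)C(C)C)C(=C)[C@@H]3C(=O)[C@@](O)(CO[Si](C)(C)C(C)(C)C)[C@@](O)(C=C)[C@@]3(C)[C@H]2O1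
F8 | step 17 | 2β,8β,9α-triol | CC1(C)O[C@H]2[C@@H](O[Si](C(C)C)(C(C)C)C(C)C)C(=C)[C@@H]3[C@@H](O)[C@@](O)(CO[Si](C)(C)C(C)(C)C)[C@@](O)(C=C)[C@@]3(C)[C@H]2O1
F9 | step 30 | C2 alcohol of 36 with the acetonide retained | CC1(C)O[C@H]2[C@@H](O[Si](C(C)C)(C(C)C)C(C)C)C(=C)[C@@H]3[C@@H](OC(C)=O)[C@@]4(O)[C@H](/C=C(CO[Si](c5ccccc5)(c5ccccc5)C(C)(C)C)\C=C/[C@@H](O)[C@@]3(C)[C@H]2O1)OC(=O)[C@@H]4C
A1 | alternative 1 | ethyl (1S,2S)-2-formyl-2-methyl-5-oxocyclohex-3-ene-1-carboxylate | O=C1C[C@H](C(=O)OCC)[C@@](C)(C=O)C=C1
A2 | alternative 2 | seco C6 enal carrying the 2-(triisopropylsilyloxy)-3-methylfuran on C9 | CC(=O)O[C@H]1[C@@H](O[Si](C)(C)C(C)(C)C)C(=C)[C@H]([C@@H](OC(C)=O)c2coc(O[Si](C(C)C)(C(C)C)C(C)C)c2C)[C@]([C@H](OC(C)=O)/C=C\C(=C)C=O)(C)[C@H]1OC(C)=O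
A3 | alternative 2 | tricyclic butenolide with C6 carbinol and exocyclic C5 methylidene | CC(=O)O[C@H]1[C@@H](O[Si](C)(C)C(C)(C)C)C(=C)[C@@H]2[C@@H](OC(C)=O)C3=C(C)C(=O)O[C@H]3[C@@H](O)C(=C)/C=C\[C@@H](OC(C)=O)[C@@]2(C)[C@H]1OC(C)=O
A4 | alternative 3 | tricyclic C8 alcohol C4 mesylate with the C3–C8 bond (C3, C4 and C8 not assigned) | CC4(C)O[C@H]1[C@@H](O[Si](C)(C)C(C)(C)C)C(=C)[C@@H]2[C@@H](OCOC)C5(O)[C@@H](O[Si](CC)(CC)CC)C=C(CO[Si](C)(C)C(C)(C)C)C(OS(C)(=O)=O)C5[C@@H](OCOC)[C@@]2(C)[C@H]1O4
A5 | alternative 3 | bicyclic ten-membered C8 ketone with the Z,Z-diene | CC4(C)O[C@H]1[C@@H](O[Si](C)(C)C(C)(C)C)C(=C)[C@@H]2[C@@H](OCOC)C(=O)[C@H](/C=C(CO[Si](C)(C)C(C)(C)C)\C=C/[C@@H](OCOC)[C@@]2(C)[C@H]1O4)O[Si](CC)(CC)CC
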